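Readings and results come from a simulation on assumed constants, noise included.

The winter run's mono adduct tops out at 25.1% and the summer run's at 24.3%, a gap of 0.8 percentage points, although the summer run charges more substrate. So the next flask's recipe should follow from a ratio, not from the charges.

| flask | substrate | reagent | capture agent | remark | time |
|---|---|---|---|---|---|
| winter | 0.40 M | 0.40 M | 0.24 M | run made earlier |  |
| summer | 0.60 M | 0.40 M | 0.24 M | run made earlier |  |
| flask | 0.80 M | 0.400 M | 0.240 M |  | 6.0 min |

- winter (time / min: mono adduct / %, bis adduct / %): 0.833: 17.6, 4.7; 1.50: 22.6, 10.2; 2.50: 24.7, 17.0; 3.00: 25.0, 19.6; 4.00: 25.1, 23.9; 5.00: 24.7, 26.6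
- summer (time / min: mono adduct / %, bis adduct / %): 0.833: 17.0, 4.4; 1.50: 21.3, 7.9; 2.50: 23.3, 12.9; 3.00: 24.0, 13.7; 4.00: 24.3, 16.4; 5.00: 24.3, 17.4

(each reading ± 0.3 percentage points)

- a reading or a percentage of bis adduct counts all its forms, free or not

1. equivalents of reagent to substrate, everything else as given, that leave most mono adduct at 6.0 min
2. the amount of mono adduct then, in percent of the substrate charged
3. the amount of mono adduct with the amounts as given

Let s be the fraction of substrate that neither adduct holds. We assume a scheme of two additions on the same c(reagent); in it, s/m at the mono adduct peak, where mono adduct is made as fast as it is used, stands for the second-step rate constant over the first-step one. We call this reading the apparent selectivity factor κ, and any further loss of mono adduct sits inside it. The winter run at 4.00 min reads κ = 2.03. Two equal, independent sites would give 0.5, so this reading stands 4.06 times above the statistical zero.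

Integrating gives our curve, m = (s^κ − s)/(1 − κ). Its peak is 24.8% at s = 50.3%, and reaching it costs 0.746 equiv of reagent, or 0.597 M. The given charge of 0.500 equiv falls short, which makes reagent the limiting reagent. With κ rounded to 2, using all of it leaves s = 63.4% and m = 23.2%. We would therefore charge above 0.746 equiv.

The forecast gives 22.7% as charged and 24.8% at 0.85 equiv, adding that “the optimum is flat”.

The flask gives 21.8% as charged and 24.1% at 0.805 equiv.

    substrate + reagent → mono adduct (k = 0.0150 M⁻¹ s⁻¹)
    reagent + mono adduct → bis adduct (k = 0.0270 M⁻¹ s⁻¹)
    reagent + bis adduct ⇌ idle adduct, settled at all times (K = 2.30 M⁻¹)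
    mono adduct + capture agent → trapped intermediate (k = 0.00170 M⁻¹ s⁻¹)

At 6.00 min the flask as charged has 1.5% of its reagent and 63% of its substrate left. With the 2.78% of trapped intermediate, which neither adduct holds, s is 65.9%, and the curve gives 22.3% of mono adduct. In a neighbouring flask with 0.20 M of substrate, its other charges and time as in the flask, s is 31.5%, below the curve's peak position; the curve gives 21.2%, and that neighbouring flask holds 20.9%.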